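**Plan**

- Retrosynthesis: the quinone is unmasked last from a 1,4-dimethoxyarene. The long side chain is cut between its ketone carbon and the allylic CH2 (Weinreb amide plus allyl sulfone anion). The short side chain is cut at its CH2–CH= bond (acetyl enolate plus isobutenyl bromide). The acetyl and CH2CO2H groups are then reconnected, with one extra carbon, as the C=C of a cyclohexenone (ozonolysis in reverse). Last, the cyclopentane bond between the ring carbon carrying the CH2C(=O) chain and its ring CH2 neighbour is cut.
- Enabling feature: the two cis quaternary carbons C1 and C2 of the cyclopentane, its three CH2 groups, the acyl carbon on C1 and the CH2–C(=O) unit on C2 form the skeleton of a cis-fused hydrindenone. The cyclohexa-2,5-dienone that precedes it has a mirror plane through its quaternary carbon and its carbonyl group, so closing the five-membered ring onto one of its two β-methyl enone arms creates both stereocentres at once.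
- Forward order: the six-membered ring comes from 2-methylcyclohexane-1,3-dione (steps 1–5). The cyclopentane closes in step 6 and the six-membered ring is opened in step 7. The aryl sulfone fragment (steps 9–13) is joined in step 14 and the isobutenyl group in step 15. The sulfone and the methyl ethers are removed in steps 16 and 17.
- Stereochemistry: both quaternary centres are set in step 6 (the chiral copper catalyst chooses the enone arm, the tether enforces cis fusion). The E-alkene is set by the SN2′ epoxide opening of step 11.

Key step: step 6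

Assumption: the (S,R,R) phosphoramidite is taken to select the enone arm that leads to the (3aR,7aR) bicycle; if the sense of induction is the opposite, its mirror-image ligand is used.

**Route**

Step 1
Reactants: 1 2-methylcyclohexane-1,3-dione; 2 allyl bromide
Product: 3 2-allyl-2-methylcyclohexane-1,3-dione
Conditions: 1 M NaOH aq., 25 °C
Reagents that add atoms: none
Why: C-alkylation of the stabilised dione enolate with a reactive allylic halide in water is the standard entry to 2,2-disubstituted cyclohexane-1,3-diones.

Step 2
Reactants: 3 2-allyl-2-methylcyclohexane-1,3-dione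
Product: 5 6-allyl-6-methylcyclohexa-1,4-diene-1,5-diyl bis(trifluoromethanesulfonate), via mono enol triflate 4 (not isolated)
Conditions: KN(SiMe3)2 (1.1 equiv) then PhNTf2 (1.1 equiv), THF, −78 °C; sequence repeated in the same flask
Reagents that add atoms: N-phenylbis(trifluoromethanesulfonimide), O=S(=O)(N(c1ccccc1)S(=O)(=O)C(F)(F)F)C(F)(F)F
Why: each ketone can enolise only away from the quaternary carbon, so two successive kinetic enolate O-triflations should give the bis(enol triflate) with both double bonds fixed inside the ring and the ring CH2 between them.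

Step 3
Reactants: 5 6-allyl-6-methylcyclohexa-1,4-diene-1,5-diyl bis(trifluoromethanesulfonate)
Product: 6 6-allyl-1,5,6-trimethylcyclohexa-1,4-diene
Conditions: MeMgBr (2.6 equiv), Fe(acac)3 (10 mol%), THF/NMP, −30 to 0 °C
Reagents that add atoms: methylmagnesium bromide, C[Mg]Br
Why: iron-catalysed Kumada-type cross-coupling of enol triflates with methyl Grignard reagents works next to quaternary carbons and leaves an isolated terminal alkene untouched.

Step 4
Reactants: 6 6-allyl-1,5,6-trimethylcyclohexa-1,4-diene
Product: 8 6-(3-iodopropyl)-1,5,6-trimethylcyclohexa-1,4-diene, via alkylzirconocene chloride 7 (not isolated)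
Conditions: Cp2Zr(H)Cl, THF, 25 °C; then I2, 0 °C
Reagents that add atoms: iodine, II
Why: hydrozirconation engages only the monosubstituted alkene and places zirconium on the terminal carbon (the trisubstituted ring alkenes beside the quaternary carbon are inert), and iodinolysis of the C–Zr bond gives the primary iodide.

Step 5
Reactants: 8 6-(3-iodopropyl)-1,5,6-trimethylcyclohexa-1,4-diene
Product: 9 4-(3-iodopropyl)-3,4,5-trimethylcyclohexa-2,5-dien-1-one
Conditions: CrO3, 3,5-dimethylpyrazole, CH2Cl2, −20 °C
Reagents that add atoms: chromium trioxide, O=[Cr](=O)=O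
Why: allylic oxidation with the CrO3–3,5-dimethylpyrazole complex converts the doubly allylic ring CH2 of a 1,4-cyclohexadiene into the cross-conjugated dienone, and primary alkyl iodides are inert to hexavalent chromium reagents of this kind.

Step 6
Reactants: 9 4-(3-iodopropyl)-3,4,5-trimethylcyclohexa-2,5-dien-1-one
Product: 12 (3aR,7aR)-3a,7,7a-trimethyl-1,2,3,3a,4,7a-hexahydro-5H-inden-5-one, via alkylzinc iodide 10 (not isolated), via zinc dienolate 11 (not isolated)
Conditions: Zn dust (activated), LiCl, THF, 25 °C; then Cu(OTf)2 (5 mol%), (S,R,R)-BINOL bis(1-phenylethyl)phosphoramidite (10 mol%), THF/toluene, −30 to 0 °C; aq. NH4Cl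
Reagents that add atoms: none
Why: Proposed new method: zinc inserts into the C–I bond, the divalent copper salt is reduced by the organozinc to a monovalent copper–phosphoramidite complex that takes over the alkyl group, and the alkylcopper binds one enone arm, adds at its β-carbon through a trivalent copper intermediate and reductively eliminates to the zinc dienolate, which is protonated on work-up. The closest known reactions are copper–phosphoramidite-catalysed dialkylzinc additions that desymmetrise 4,4-disubstituted cyclohexa-2,5-dienones and copper-catalysed asymmetric conjugate additions that build quaternary carbons on β-methyl enones. The cyclopentane closes by 5-exo-trig attack of the chain terminus on C3 of the dienone. The old C4 becomes stereogenic because the ligand on copper selects one of the two enantiotopic enone arms, and the new quaternary centre at C3 is fixed relative to it because a three-carbon tether can reach the β-carbon only from its own face, which enforces cis fusion with both methyl groups on the other face. The step needs arm selectivity and conjugate rather than carbonyl addition: the mirror symmetry of 9 means that the arm choice alone defines the enantiomer, the short tether favours intramolecular delivery, and the soft alkylcopper favours 1,4-addition.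

Step 7
Reactants: 12 (3aR,7aR)-3a,7,7a-trimethyl-1,2,3,3a,4,7a-hexahydro-5H-inden-5-one
Product: 14 2-[(1R,2R)-2-acetyl-1,2-dimethylcyclopentyl]acetic acid, via ozonide 13 (not isolated)
Conditions: O3, CH2Cl2, −78 °C; then 30% H2O2, THF/H2O, 25 to 40 °C
Reagents that add atoms: ozone, [O-][O+]=O; hydrogen peroxide, OO
Why: ozonolysis of a cyclic β-methyl enone with oxidative work-up cleaves the C=C bond to the methyl ketone and degrades the α-keto aldehyde terminus by one carbon (lost as formic acid) to the carboxylic acid, without touching either quaternary stereocentre.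

Step 8
Reactants: 14 2-[(1R,2R)-2-acetyl-1,2-dimethylcyclopentyl]acetic acid
Product: 16 2-[(1R,2R)-2-acetyl-1,2-dimethylcyclopentyl]-N-methoxy-N-methylacetamide, via acyl imidazolide 15 (not isolated)
Conditions: 1,1'-carbonyldiimidazole, CH2Cl2, 25 °C; then MeNH(OMe)·HCl
Reagents that add atoms: N,O-dimethylhydroxylamine hydrochloride, CNOC.Cl
Why: activation of the acid as its imidazolide and aminolysis is a standard Weinreb amide synthesis that needs no strong base and so leaves the methyl ketone alone.

Step 9
Reactants: 17 4-methoxy-2-methylphenol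
Product: 18 2-bromo-4-methoxy-6-methylphenol
Conditions: N-bromosuccinimide, i-Pr2NH (10 mol%), CH2Cl2, 0 °C
Reagents that add atoms: N-bromosuccinimide, O=C1CCC(=O)N1Br
Why: electrophilic aromatic bromination directed by the free hydroxyl group goes to the only open ortho position, the para position being blocked by the methoxy group.

Step 10
Reactants: 18 2-bromo-4-methoxy-6-methylphenol
Product: 19 1-bromo-2,5-dimethoxy-3-methylbenzene
Conditions: MeI, K2CO3, acetone, reflux
Reagents that add atoms: iodomethane, CI
Why: Williamson O-methylation of the phenol gives the hydroquinone dimethyl ether that will later be oxidised to the quinone.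

Step 11
Reactants: 19 1-bromo-2,5-dimethoxy-3-methylbenzene; 20 2-methyl-2-vinyloxirane (isoprene monoxide, racemic)
Product: 22 (2E)-4-(2,5-dimethoxy-3-methylphenyl)-2-methylbut-2-en-1-ol, via aryl Grignard reagent 21 (not isolated)
Conditions: Mg, THF; then CuI (10 mol%), 20, −30 °C; aq. NH4Cl
Reagents that add atoms: none
Why: copper-catalysed SN2′ opening of a vinyl epoxide by a Grignard reagent puts the aryl group on the terminal vinyl carbon and should give mainly the E-trisubstituted allylic alcohol, as is general for isoprene monoxide.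

Step 12
Reactants: 22 (2E)-4-(2,5-dimethoxy-3-methylphenyl)-2-methylbut-2-en-1-ol
Product: 23 1-[(2E)-4-bromo-3-methylbut-2-en-1-yl]-2,5-dimethoxy-3-methylbenzene
Conditions: CBr4, PPh3, CH2Cl2, 0 °C
Reagents that add atoms: tetrabromomethane, BrC(Br)(Br)Br
Why: the Appel reaction converts the primary allylic alcohol into the bromide by SN2 displacement without allylic transposition or loss of alkene geometry.

Step 13
Reactants: 23 1-[(2E)-4-bromo-3-methylbut-2-en-1-yl]-2,5-dimethoxy-3-methylbenzene
Product: 24 1-[(2E)-3-methyl-4-(phenylsulfonyl)but-2-en-1-yl]-2,5-dimethoxy-3-methylbenzene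
Conditions: PhSO2Na, DMF, 25 °C
Reagents that add atoms: sodium benzenesulfinate, [Na+].[O-]S(=O)c1ccccc1
Why: S-alkylation of the sulfinate by the primary allylic bromide (SN2) gives the allyl sulfone with the E geometry retained.

Step 14
Reactants: 24 1-[(2E)-3-methyl-4-(phenylsulfonyl)but-2-en-1-yl]-2,5-dimethoxy-3-methylbenzene; 16 2-[(1R,2R)-2-acetyl-1,2-dimethylcyclopentyl]-N-methoxy-N-methylacetamide
Product: 27 (4E)-1-[(1R,2R)-2-acetyl-1,2-dimethylcyclopentyl]-6-(2,5-dimethoxy-3-methylphenyl)-4-methyl-3-(phenylsulfonyl)hex-4-en-2-one (both C3 epimers), via lithiated sulfone 25 (not isolated), via lithium aminal alkoxide 26 (not isolated)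
Conditions: 24 (1.3 equiv), n-BuLi, THF, −78 °C; then 16, −78 to −30 °C; aq. NH4Cl
Reagents that add atoms: none
Why: an α-sulfonyl allyl carbanion acylates at its α-carbon with a Weinreb amide, whose chelated tetrahedral adduct persists until the quench, so little excess anion is needed and the hindered, much less acidic methyl ketone should be left alone.

Step 15
Reactants: 27 (4E)-1-[(1R,2R)-2-acetyl-1,2-dimethylcyclopentyl]-6-(2,5-dimethoxy-3-methylphenyl)-4-methyl-3-(phenylsulfonyl)hex-4-en-2-one; 28 1-bromo-2-methylprop-1-ene
Product: 29 (4E)-6-(2,5-dimethoxy-3-methylphenyl)-1-[(1R,2R)-1,2-dimethyl-2-(4-methylpent-3-enoyl)cyclopentyl]-4-methyl-3-(phenylsulfonyl)hex-4-en-2-one (both C3 epimers)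
Conditions: LiN(SiMe3)2 (2.3 equiv), Pd2(dba)3 (2.5 mol%), P(t-Bu)3 (6 mol%), THF, 25 to 50 °C; aq. NH4Cl
Reagents that add atoms: none
Why: in this palladium-catalysed α-alkenylation of a ketone enolate with an alkenyl bromide, the first equivalent of base parks the keto sulfone as its unreactive stabilised anion and the second forms the only other possible enolate, at the acetyl methyl group, which couples through zerovalent palladium to give the β,γ-unsaturated ketone.

Step 16
Reactants: 29 (4E)-6-(2,5-dimethoxy-3-methylphenyl)-1-[(1R,2R)-1,2-dimethyl-2-(4-methylpent-3-enoyl)cyclopentyl]-4-methyl-3-(phenylsulfonyl)hex-4-en-2-one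
Product: 30 (4E)-6-(2,5-dimethoxy-3-methylphenyl)-1-[(1R,2R)-1,2-dimethyl-2-(4-methylpent-3-enoyl)cyclopentyl]-4-methylhex-4-en-2-one
Conditions: SmI2 (2.5 equiv), THF/MeOH, −78 °C
Reagents that add atoms: none
Why: single-electron reductive desulfonylation of a β-keto sulfone gives a samarium dienolate that is protonated kinetically at the α-carbon, so the alkene stays out of conjugation and keeps its E geometry while the other ketone is not reduced at this temperature.

Step 17
Reactants: 30 (4E)-6-(2,5-dimethoxy-3-methylphenyl)-1-[(1R,2R)-1,2-dimethyl-2-(4-methylpent-3-enoyl)cyclopentyl]-4-methylhex-4-en-2-one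
Product: 31 2-[(2E)-6-[(1R,2R)-1,2-dimethyl-2-(4-methylpent-3-enoyl)cyclopentyl]-3-methyl-5-oxohex-2-en-1-yl]-6-methylcyclohexa-2,5-diene-1,4-dione (CNP0111393.1)
Conditions: (NH4)2Ce(NO3)6 (2.5 equiv), MeCN/H2O, 0 °C
Reagents that add atoms: water, O
Why: oxidative demethylation of a para-dimethoxyarene by the tetravalent cerium salt gives the para-quinone in a short, cold reaction that trisubstituted alkenes and β,γ-unsaturated ketones should tolerate.

**Compound list**

1 | 2-methylcyclohexane-1,3-dione | CC1C(=O)CCCC1=O | starting material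
2 | allyl bromide | C=CCBr | starting material
3 | 2-allyl-2-methylcyclohexane-1,3-dione | C=CCC1(C)C(=O)CCCC1=O | intermediate
4 | 6-allyl-6-methyl-5-oxocyclohex-1-en-1-yl trifluoromethanesulfonate (racemic) | C=CCC1(C)C(=O)CCC=C1OS(=O)(=O)C(F)(F)F | intermediate (not isolated)
5 | 6-allyl-6-methylcyclohexa-1,4-diene-1,5-diyl bis(trifluoromethanesulfonate) | C=CCC1(C)C(OS(=O)(=O)C(F)(F)F)=CCC=C1OS(=O)(=O)C(F)(F)F | intermediate
6 | 6-allyl-1,5,6-trimethylcyclohexa-1,4-diene | C=CCC1(C)C(C)=CCC=C1C | intermediate
7 | [3-(1,2,6-trimethylcyclohexa-2,5-dien-1-yl)propyl]zirconocene chloride | Cl[Zr](CCCC1(C)C(C)=CCC=C1C)(C1C=CC=C1)C1C=CC=C1 | intermediate (not isolated)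
8 | 6-(3-iodopropyl)-1,5,6-trimethylcyclohexa-1,4-diene | ICCCC1(C)C(C)=CCC=C1C | intermediate
9 | 4-(3-iodopropyl)-3,4,5-trimethylcyclohexa-2,5-dien-1-one | CC1=CC(=O)C=C(C)C1(C)CCCI | intermediate
10 | [3-(1,2,6-trimethyl-4-oxocyclohexa-2,5-dien-1-yl)propyl]zinc iodide | CC1=CC(=O)C=C(C)C1(C)CCC[Zn]I | intermediate (not isolated)
11 | iodozinc dienolate of 12 (cis-fused, same configuration as 12) | C1=C(C)[C@]2(C)CCC[C@]2(C)C=C1O[Zn]I | intermediate (not isolated)
12 | (3aR,7aR)-3a,7,7a-trimethyl-1,2,3,3a,4,7a-hexahydro-5H-inden-5-one | O=C1C=C(C)[C@]2(C)CCC[C@]2(C)C1 | intermediate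
13 | ozonide (1,2,4-trioxolane) of 12 across C6–C7 | C1(O2)OOC2(C)[C@]3(C)CCC[C@]3(C)CC1=O | intermediate (not isolated)
14 | 2-[(1R,2R)-2-acetyl-1,2-dimethylcyclopentyl]acetic acid | CC(=O)[C@]1(C)CCC[C@]1(C)CC(=O)O | intermediate
15 | 1-{2-[(1R,2R)-2-acetyl-1,2-dimethylcyclopentyl]acetyl}imidazole | CC(=O)[C@]1(C)CCC[C@]1(C)CC(=O)n1ccnc1 | intermediate (not isolated)
16 | 2-[(1R,2R)-2-acetyl-1,2-dimethylcyclopentyl]-N-methoxy-N-methylacetamide | CC(=O)[C@]1(C)CCC[C@]1(C)CC(=O)N(C)OC | intermediate
17 | 4-methoxy-2-methylphenol | COc1ccc(O)c(C)c1 | starting material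
18 | 2-bromo-4-methoxy-6-methylphenol | COc1cc(C)c(O)c(Br)c1 | intermediate
19 | 1-bromo-2,5-dimethoxy-3-methylbenzene | COc1cc(C)c(OC)c(Br)c1 | intermediate
20 | 2-methyl-2-vinyloxirane (racemic) | CC1(C=C)CO1 | starting material
21 | (2,5-dimethoxy-3-methylphenyl)magnesium bromide | COc1cc(C)c(OC)c([Mg]Br)c1 | intermediate (not isolated)
22 | (2E)-4-(2,5-dimethoxy-3-methylphenyl)-2-methylbut-2-en-1-ol | OC/C(C)=C/Cc1cc(OC)cc(C)c1OC | intermediate
23 | 1-[(2E)-4-bromo-3-methylbut-2-en-1-yl]-2,5-dimethoxy-3-methylbenzene | BrC/C(C)=C/Cc1cc(OC)cc(C)c1OC | intermediate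
24 | 1-[(2E)-3-methyl-4-(phenylsulfonyl)but-2-en-1-yl]-2,5-dimethoxy-3-methylbenzene | O=S(=O)(C/C(C)=C/Cc1cc(OC)cc(C)c1OC)c1ccccc1 | intermediate
25 | α-lithio derivative of sulfone 24 | [Li]C(/C(C)=C/Cc1cc(OC)cc(C)c1OC)S(=O)(=O)c1ccccc1 | intermediate (not isolated)
26 | lithium N,O-aminal alkoxide from 16 and 25 | CC(=O)[C@]1(C)CCC[C@]1(C)CC(O[Li])(N(C)OC)C(/C(C)=C/Cc1cc(OC)cc(C)c1OC)S(=O)(=O)c1ccccc1 | intermediate (not isolated)
27 | (4E)-1-[(1R,2R)-2-acetyl-1,2-dimethylcyclopentyl]-6-(2,5-dimethoxy-3-methylphenyl)-4-methyl-3-(phenylsulfonyl)hex-4-en-2-one (both C3 epimers) | CC(=O)[C@]1(C)CCC[C@]1(C)CC(=O)C(/C(C)=C/Cc1cc(OC)cc(C)c1OC)S(=O)(=O)c1ccccc1 | intermediate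
28 | 1-bromo-2-methylprop-1-ene | CC(C)=CBr | starting material
29 | (4E)-6-(2,5-dimethoxy-3-methylphenyl)-1-[(1R,2R)-1,2-dimethyl-2-(4-methylpent-3-enoyl)cyclopentyl]-4-methyl-3-(phenylsulfonyl)hex-4-en-2-one (both C3 epimers) | CC(C)=CCC(=O)[C@]1(C)CCC[C@]1(C)CC(=O)C(/C(C)=C/Cc1cc(OC)cc(C)c1OC)S(=O)(=O)c1ccccc1 | intermediate
30 | (4E)-6-(2,5-dimethoxy-3-methylphenyl)-1-[(1R,2R)-1,2-dimethyl-2-(4-methylpent-3-enoyl)cyclopentyl]-4-methylhex-4-en-2-one | CC(C)=CCC(=O)[C@]1(C)CCC[C@]1(C)CC(=O)C/C(C)=C/Cc1cc(OC)cc(C)c1OC | intermediate
31 | 2-[(2E)-6-[(1R,2R)-1,2-dimethyl-2-(4-methylpent-3-enoyl)cyclopentyl]-3-methyl-5-oxohex-2-en-1-yl]-6-methylcyclohexa-2,5-diene-1,4-dione | CC(C)=CCC(=O)[C@]1(C)CCC[C@]1(C)CC(=O)C/C(C)=C/CC1=CC(=O)C=C(C)C1=O | target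

**Step count and risks**

Total: 17 steps. Longest linear sequence: 12 steps (steps 1–8 and 14–17).

Step 6 (highest risk). The ligand may discriminate poorly between the two enantiotopic enone arms, or a radical ring closure during zinc insertion may erode the enantiomeric purity. The fallback closes the ring without asymmetric induction and separates the enantiomers classically. Setting out from 9, slow addition of Bu3SnH with AIBN in benzene at 80 °C should close the same bond by a 5-exo-trig radical conjugate addition and give the racemic cis-fused hydrindenone F1. Ozonolysis under the conditions of step 7 would take it through the racemic ozonide F2 to the racemic keto acid F3. This acid is resolved by crystallising its salt with 1-phenylethylamine, the diastereomerically pure salt F4 (the amine is used as the enantiomer whose salt with 14 proves the less soluble one). Acidification of F4 releases 14, where the route is rejoined.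

Step 15. The stabilised keto sulfone anion may interfere, by alkenylation at the sulfonyl-bearing carbon or by inhibiting the catalyst, or the more acidic product may be alkenylated a second time. The fallback attaches the isobutenyl group before the fragments are joined. Setting out from 16, the same palladium-catalysed enolate alkenylation with 28 (LiN(SiMe3)2, 1.1 equiv), now on a substrate with a single ketone enolate, should give the alkenylated Weinreb amide F5. F5 is then added at −78 °C to 2.5 equivalents of 25: the first equivalent converts the skipped enone into its lithium dienolate, which is a poor nucleophile toward the amide at this temperature, and a further equivalent adds to the amide to give the dilithium aminal adduct F6. Quenching F6 with aq. NH4Cl gives 29, where the route is rejoined.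

Step 2. The second enolisation may be incomplete, or the first enol triflate may be lost under the basic conditions. The fallback installs the two ring methyl groups by carbonyl addition and elimination instead of cross-coupling. Setting out from 3, excess MeMgBr with anhydrous CeCl3 in THF at −78 °C should add to both carbonyl groups, through the hydroxy ketone F7, to give the ditertiary diol F8 as a mixture of diastereomers. Twofold dehydration of F8 with Burgess reagent in warm toluene then gives 6, any isomer with an exocyclic double bond being removed by chromatography, and the route is rejoined at 6.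

**Further compounds**

F1 | step 6 | racemic cis-3a,7,7a-trimethyl-1,2,3,3a,4,7a-hexahydro-5H-inden-5-one (relative configuration shown) | O=C1C=C(C)[C@]2(C)CCC[C@]2(C)C1
F2 | step 6 | racemic ozonide of F1 (not isolated, relative configuration shown) | C1(O2)OOC2(C)[C@]3(C)CCC[C@]3(C)CC1=O
F3 | step 6 | racemic cis-2-(2-acetyl-1,2-dimethylcyclopentyl)acetic acid (relative configuration shown) | CC(=O)[C@]1(C)CCC[C@]1(C)CC(=O)O
F4 | step 6 | 1-phenylethylammonium 2-[(1R,2R)-2-acetyl-1,2-dimethylcyclopentyl]acetate (one diastereomer; the structure does not show the hand of the amine) | CC(=O)[C@]1(C)CCC[C@]1(C)CC(=O)[O-].CC([NH3+])c1ccccc1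
F5 | step 15 | N-methoxy-N-methyl-2-[(1R,2R)-1,2-dimethyl-2-(4-methylpent-3-enoyl)cyclopentyl]acetamide | CC(C)=CCC(=O)[C@]1(C)CCC[C@]1(C)CC(=O)N(C)OC
F6 | step 15 | dilithium adduct of F5 and 25 (lithium dienolate and lithium N,O-aminal alkoxide, not isolated) | CC(C)=CC=C(O[Li])[C@]1(C)CCC[C@]1(C)CC(O[Li])(N(C)OC)C(/C(C)=C/Cc1cc(OC)cc(C)c1OC)S(=O)(=O)c1ccccc1
F7 | step 2 | 2-allyl-3-hydroxy-2,3-dimethylcyclohexan-1-one (racemic, mixture of diastereomers, not isolated) | C=CCC1(C)C(=O)CCCC1(C)O
F8 | step 2 | 2-allyl-1,2,3-trimethylcyclohexane-1,3-diol (mixture of diastereomers) | C=CCC1(C)C(C)(O)CCCC1(C)O
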